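**Plan**
1. Enabling feature: ring A is the nine-membered ring N–C(=O)–Cα–Cq–CH2–CH2–CH(OH)–CH(CH3)–CH2, with two adjacent quaternary carbons (Cα next to the lactam C=O, Cq bearing CH2OAc). Read with Cq–CH=CH it is a γ,δ-unsaturated amide, and its N–CH2–CH(CH3)–CH(O)–CH segment is a 2-alkenyl-3-oxy-4-methylpyrrolidine.
2. Cuts, in retro order: CH(CO2Me)–CH(allylic) of ring E; N–CH2 of ring B; CH2–C(sp2) of ring C; then N–C(=O) and Cα–Cq of ring A together.
3. Forward ring order: pyrrolidine; ring A by four-atom ring expansion (ring D comes in with the acid chloride); ring C by B-alkyl Suzuki coupling; ring B by N-alkylation; ring E by carbenoid C–H insertion.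
4. Fragments: acid chloride 8 (from 1, 2, 5); ester 14 (from 9, 12); pyrrolidine aldehyde 27 (from 15, 16). 14 and 27 give allyl amine 32.
5. Stereochemistry: CH(O) and pyrrolidine C2 come from a Schöllkopf syn aldol, CHCH3 from a syn-selective Rh hydroboration, and the ring B/C bridge CH from benzyl (R)-glycidyl ether by a retentive Rh allylation. C2 is consumed to set Cq and, through the chair and the enolate geometry, Cα. Cα then dictates the allylic CH of ring E, and convex-face protonation sets the ester CH.

Key step: step 20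

Labels: Cα and Cq as above. Ring A is the nine-membered lactam, B the six-membered lactam, C the cycloheptene, D the cyclopentene, E the ester-bearing cyclopentane. TBS = tert-butyldimethylsilyl, PMB = 4-methoxybenzyl, Bn = benzyl, Ms = methanesulfonyl.
Remark on the stereochemical pairing: an amine adds to an unsymmetrical ketene past the smaller substituent, so the bromocyclopentenyl group is expected syn to O−. Through a chair this maps onto the target only from the 2,3-cis pyrrolidine (2S at the alkenyl carbon) carrying the E alkene (CH2OSi trans and CH(vinyl)CH2OBn cis to the ring), so 32 is built that way.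
Assumption: 1, 2, 5, 9, 12, 15 and 16 are taken as commercial.

Step 1
Reactants: 1 1,2-dibromocyclopentene; 2 tert-butyl bromoacetate
Product: 4 tert-butyl 2-(2-bromocyclopent-1-en-1-yl)acetate, via Reformatsky reagent 3 (not isolated)
Conditions: Zn, Me3SiCl (cat.), THF, 40 °C; then 1 (2 equiv), Pd(dba)2 (2 mol %), P(t-Bu)3 (4 mol %), THF, rt
Reagents that add atoms: none
Why: Negishi-type coupling of a Reformatsky reagent with a vinyl bromide, held at mono-substitution by excess dibromide and by the greater hindrance of the remaining C–Br bond.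

Step 2
Reactants: 4 tert-butyl 2-(2-bromocyclopent-1-en-1-yl)acetate; 5 methyl acrylate
Product: 6 1-tert-butyl 5-methyl 2-(2-bromocyclopent-1-en-1-yl)pentanedioate (racemic)
Conditions: LiN(i-Pr)2, THF, −78 °C; 5 (1.0 equiv), −78 °C; AcOH
Reagents that add atoms: none
Why: Michael addition of the lithium dienolate, which reacts at its α-carbon, to the acrylate; the racemic centre formed here is erased later in the ketene.

Step 3
Reactants: 6 1-tert-butyl 5-methyl 2-(2-bromocyclopent-1-en-1-yl)pentanedioate
Product: 7 2-(2-bromocyclopent-1-en-1-yl)-5-methoxy-5-oxopentanoic acid (racemic)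
Conditions: CF3CO2H, CH2Cl2, 0 °C → rt
Reagents that add atoms: none
Why: Acidolysis of the tert-butyl ester by loss of isobutene leaves the methyl ester and the vinyl bromide untouched.

Step 4
Reactants: 7 2-(2-bromocyclopent-1-en-1-yl)-5-methoxy-5-oxopentanoic acid
Product: 8 methyl 4-(2-bromocyclopent-1-en-1-yl)-5-chloro-5-oxopentanoate (racemic acid chloride)
Conditions: (COCl)2, DMF (cat.), CH2Cl2, 0 °C → rt, used crude
Reagents that add atoms: oxalyl chloride O=C(Cl)C(=O)Cl
Why: Vilsmeier-type activation turns the acid into the acid chloride without base, so the acidic α-C–H is not disturbed.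

Step 5
Reactants: 9 benzyl (R)-glycidyl ether
Product: 10 (2R)-1-(benzyloxy)but-3-en-2-ol
Conditions: Me3SI, n-BuLi, THF, −10 °C → rt
Reagents that add atoms: trimethylsulfonium iodide C[S+](C)C.[I-]
Why: Dimethylsulfonium methylide opens the epoxide at its CH2 end and a second ylide equivalent induces loss of Me2S (one-carbon homologation of an epoxide to an allylic alcohol), so the C–O stereocentre is not touched.

Step 6
Reactants: 10 (2R)-1-(benzyloxy)but-3-en-2-ol
Product: 11 (2R)-1-(benzyloxy)but-3-en-2-yl methyl carbonate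
Conditions: ClCO2Me, pyridine, CH2Cl2, 0 °C
Reagents that add atoms: methyl chloroformate COC(=O)Cl
Why: Simple O-acylation installs the leaving group for the allylic substitution.

Step 7
Reactants: 11 (2R)-1-(benzyloxy)but-3-en-2-yl methyl carbonate; 12 dimethyl malonate
Product: 13 dimethyl 2-[(2S)-1-(benzyloxy)but-3-en-2-yl]propanedioate
Conditions: 12, NaH, THF; RhCl(PPh3)3 (5 mol %), P(OMe)3 (20 mol %), THF, 30 °C
Reagents that add atoms: none
Why: Rhodium-catalysed allylic alkylation of a secondary allylic carbonate runs through a configurationally stable enyl complex, so the malonate enters at the branched carbon with net retention and sets the ring B/C bridge CH.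

Step 8
Reactants: 13 dimethyl 2-[(2S)-1-(benzyloxy)but-3-en-2-yl]propanedioate
Product: 14 methyl (3R)-3-[(benzyloxy)methyl]pent-4-enoate
Conditions: NaCl, H2O, DMSO, 150 °C
Reagents that add atoms: none
Why: Krapcho dealkoxycarbonylation removes one ester under essentially neutral conditions that neither epimerise the β-centre nor move the vinyl group.

Step 9
Reactants: 15 (2S)-2-isopropyl-3,6-dimethoxy-2,5-dihydropyrazine; 16 methacrolein
Product: 19 (1S)-1-[(2R,5S)-5-isopropyl-3,6-dimethoxy-2,5-dihydropyrazin-2-yl]-2-methylprop-2-en-1-ol, via lithiated bislactim ether 17 (not isolated), via titanium azaenolate 18 (not isolated)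
Conditions: n-BuLi, THF, −78 °C; ClTi(NEt2)3, −78 °C; 16, −78 °C; pH 7 buffer
Reagents that add atoms: none
Why: In this Schöllkopf bislactim-ether aldol the isopropyl group sends the aldehyde to the opposite ring face (future pyrrolidine C2, R at this stage), and the closed transition state of the titanium azaenolate gives the syn (threo) carbinol by 1,2-addition.

Step 10
Reactants: 19 aldol adduct
Product: 20 TBS ether of 19
Conditions: t-BuMe2SiOTf, 2,6-lutidine, CH2Cl2, 0 °C
Reagents that add atoms: tert-butyldimethylsilyl triflate CC(C)(C)[Si](C)(C)OS(=O)(=O)C(F)(F)F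
Why: Silylation of the hindered allylic alcohol with the silyl triflate gives the ether that steers the next step and lasts to the end of the route.

Step 11
Reactants: 20 TBS ether
Product: 22 (2R,3S)-3-(TBS-oxy)-3-[(2R,5S)-5-isopropyl-3,6-dimethoxy-2,5-dihydropyrazin-2-yl]-2-methylpropan-1-ol, via catechol boronate 21 (not isolated)
Conditions: catecholborane, RhCl(PPh3)3 (3 mol %), THF, rt; then H2O2, pH 7 buffer, 0 °C
Reagents that add atoms: hydrogen peroxide OO
Why: Rhodium-catalysed hydroboration of a 1,1-disubstituted allylic silyl ether gives the syn 2-methyl-1,3-dioxygen pattern (the opposite of 9-BBN), which sets CHCH3 trans to the silyloxy group of the later ring.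

Step 12
Reactants: 22 primary alcohol
Product: 23 primary mesylate of 22
Conditions: MsCl, Et3N, CH2Cl2, 0 °C
Reagents that add atoms: methanesulfonyl chloride CS(=O)(=O)Cl
Why: Standard sulfonylation activates the only free hydroxyl group.

Step 13
Reactants: 23 primary mesylate
Product: 25 methyl (2R,3S,4R)-3-(TBS-oxy)-4-methylpyrrolidine-2-carboxylate (2,3-cis, 3,4-trans), via amino ester 24 (not isolated)
Conditions: CF3CO2H (0.2 M), MeCN–H2O, rt; then K2CO3, MeCN, 50 °C
Reagents that add atoms: water O
Why: Mild acid hydrolysis of the bislactim ether frees the amino ester, whose NH2 group closes the pyrrolidine by 5-exo-tet SN2 displacement at the primary mesylate without touching a stereocentre.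

Step 14
Reactants: 25 pyrrolidine ester
Product: 26 methyl (2R,3S,4R)-3-(TBS-oxy)-1-(4-methoxybenzyl)-4-methylpyrrolidine-2-carboxylate
Conditions: 4-MeOC6H4CH2Cl, K2CO3, NaI (cat.), MeCN, 50 °C
Reagents that add atoms: 4-methoxybenzyl chloride COc1ccc(CCl)cc1
Why: N-alkylation of the secondary amine gives the nucleophilic tertiary amine that the key step needs, carrying a group that is later removable from a lactam by oxidation.

Step 15
Reactants: 26 N-PMB ester
Product: 27 (2R,3S,4R)-3-(TBS-oxy)-1-(4-methoxybenzyl)-4-methylpyrrolidine-2-carbaldehyde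
Conditions: i-Bu2AlH (1.1 equiv), toluene, −78 °C; Rochelle salt
Reagents that add atoms: none
Why: In this partial ester reduction the aluminium hemiacetal, chelated by the ring nitrogen, survives at −78 °C, and the cis aldehyde is used at once to avoid epimerisation.

Step 16
Reactants: 14 methyl (3R)-3-[(benzyloxy)methyl]pent-4-enoate; 27 pyrrolidine aldehyde
Product: 29 methyl (3S)-2-{acetoxy[(2S,3S,4R)-3-(TBS-oxy)-1-PMB-4-methylpyrrolidin-2-yl]methyl}-3-[(benzyloxy)methyl]pent-4-enoate (mixture at the two new centres), via lithium aldolate 28 (not isolated)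
Conditions: 14, LiN(i-Pr)2, THF, −78 °C; 27, −78 °C; Ac2O, −78 → 0 °C
Reagents that add atoms: acetic anhydride CC(=O)OC(C)=O
Why: Aldol addition of the lithium enolate is far faster at −78 °C than enolisation of the aldehyde, so C2 keeps its configuration; the acetate made in situ is too poor a leaving group for aziridinium formation, and both new centres vanish in step 17.

Step 17
Reactants: 29 β-acetoxy ester
Product: 30 methyl (2E,3S)-3-[(benzyloxy)methyl]-2-{[(2S,3S,4R)-3-(TBS-oxy)-1-PMB-4-methylpyrrolidin-2-yl]methylidene}pent-4-enoate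
Conditions: KOt-Bu (1.05 equiv), THF, −40 → −20 °C
Reagents that add atoms: none
Why: E1cB elimination gives the more stable E enoate (ester trans to the pyrrolidine, as known for α-sec-alkyl enoates), and allylic 1,3-strain keeps both flanking C–H bonds in the alkene plane, which protects them from deprotonation.

Step 18
Reactants: 30 E enoate
Product: 31 (2E,3S)-3-[(benzyloxy)methyl]-2-{[(2S,3S,4R)-3-(TBS-oxy)-1-PMB-4-methylpyrrolidin-2-yl]methylidene}pent-4-en-1-ol
Conditions: i-Bu2AlH (2.5 equiv), CH2Cl2, −78 °C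
Reagents that add atoms: none
Why: 1,2-Reduction of the enoate with i-Bu2AlH gives the allylic alcohol with the alkene geometry retained.

Step 19
Reactants: 31 allylic alcohol
Product: 32 (2S,3S,4R)-2-[(1E,3S)-3-[(benzyloxy)methyl]-2-(TBS-oxymethyl)penta-1,4-dien-1-yl]-3-(TBS-oxy)-1-(4-methoxybenzyl)-4-methylpyrrolidine
Conditions: t-BuMe2SiCl, imidazole, DMF, rt
Reagents that add atoms: tert-butyldimethylsilyl chloride CC(C)(C)[Si](C)(C)Cl
Why: Silylation of the primary alcohol gives a group that survives hydrogenolysis, cerium oxidation and strong base, and that can later be removed ahead of the hindered secondary TBS ether.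

Step 20
Reactants: 8 acid chloride; 32 N-PMB 2-alkenylpyrrolidine
Product: 35 methyl 3-[(3S,4R,5E,7R,8R)-4-[(2S)-1-(benzyloxy)but-3-en-2-yl]-3-(2-bromocyclopent-1-en-1-yl)-7-(TBS-oxy)-4-(TBS-oxymethyl)-1-(4-methoxybenzyl)-8-methyl-2-oxo-2,3,4,7,8,9-hexahydro-1H-azonin-3-yl]propanoate, via ketene 33 (not isolated), via acylammonium enolate 34 (not isolated)
Conditions: 32, i-Pr2NEt (3 equiv), Yb(OTf)3 (20 mol %), CH2Cl2, 23 °C; 8 (2 equiv) by syringe pump
Reagents that add atoms: none
Why: Proposed new method: i-Pr2NEt removes HCl from 8 (its C–H is both α-carbonyl and allylic) to give ketene 33, the ring nitrogen of 32 adds to the ketene carbonyl carbon in the ketene plane past the slim CH2CH2CO2Me arm, and the acylammonium enolate 34 (arm syn to N+, bromocyclopentenyl syn to O−) undergoes a charge-accelerated [3,3] shift that forms N–C(=O) and Cα–Cq and breaks N–C2. The closest known reactions are the zwitterionic ketene aza-Claisen (Bellus–Claisen type) ring expansion of N-benzyl-2-vinylpyrrolidines to E-azoninones and the Lewis-acid-catalysed acyl-Claisen of allyl amines; each fully substituted terminus has been made singly (dichloroketene; 3,3-disubstituted allyl amines), but their union has not. Ring A is not closed end to end but arises by four-atom expansion of the pyrrolidine through a bicyclic chair, so no medium-ring entropy is paid, and charge neutralisation plus release of the cis-2,3 strain drive the bond between the two fully substituted carbons. Cq is controlled by pyrrolidine C2: allylic 1,3-strain locks H–C2 in the alkene plane facing the cis CH(vinyl)CH2OBn group, nitrogen stands on one alkene face, the new bond forms on that face as nitrogen leaves, and pyrrolidine C3 sits equatorial, which also gives the E ring alkene. Cα is controlled by the enolate geometry read through the chair (arm axial, bromocyclopentenyl equatorial), and the approach of the amine and the 1,3-diaxial strain against the N-substituents favour the same geometry under Curtin–Hammett conditions. The step needs N-acylation to beat ketene dimerisation (slow addition to a strongly nucleophilic trialkylamine), the shift to beat chloride attack on the PMB group (Yb(OTf)3 holds the enolate oxygen and chloride is kept as the hindered ammonium salt), and chair to beat boat (the boat eclipses the substituents on both termini of the forming bond).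

Step 21
Reactants: 35 nine-membered E-alkenyl lactam
Product: 37 tricyclic N-PMB lactam (rings A, C, D) in which the terminal carbon of the former vinyl group is bonded to the cyclopentene carbon that carried Br, via B-alkyl borane 36 (not isolated)
Conditions: 9-BBN, THF, rt; then Pd(dppf)Cl2 (10 mol %), AsPh3, K3PO4 (aq.), DMF–THF, 50 °C, 2 mM
Reagents that add atoms: none
Why: In this B-alkyl Suzuki–Miyaura cyclisation 9-BBN selects the monosubstituted vinyl group over the ring alkene, which is flanked by Cq and CH(OTBS), and the preset bridge CH holds the borane arm on the same side as the vinyl bromide for seven-membered ring closure.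

Step 22
Reactants: 37 tricyclic N-PMB lactam
Product: 38 tricyclic N-PMB lactam with saturated ring A and free CH2OH on the bridge CH
Conditions: H2 (1 atm), Pd/C, EtOAc–EtOH, rt
Reagents that add atoms: none
Why: Catalytic hydrogenation saturates the strained E ring alkene and hydrogenolyses the benzyl ether in one operation, while the tetrasubstituted ring C/D alkene and the N-PMB lactam are inert.

Step 23
Reactants: 38 N-PMB lactam alcohol
Product: 39 N–H lactam alcohol
Conditions: (NH4)2Ce(NO3)6, MeCN–H2O, 0 °C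
Reagents that add atoms: none
Why: Oxidative cleavage of a PMB lactam by single-electron oxidation of the anisyl ring works at 0 °C, where TBS ethers and the hindered alkene survive.

Step 24
Reactants: 39 N–H lactam alcohol
Product: 40 N–H lactam mesylate
Conditions: MsCl, Et3N, CH2Cl2, 0 °C
Reagents that add atoms: methanesulfonyl chloride CS(=O)(=O)Cl
Why: Sulfonylation takes place at the only free hydroxyl group, because the lactam N–H is not mesylated under these conditions.

Step 25
Reactants: 40 N–H lactam mesylate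
Product: 41 tetracyclic lactam (rings A–D, lactam N bonded to the CH2 on the bridge CH)
Conditions: NaH, THF–DMF, 0 °C → rt
Reagents that add atoms: none
Why: Intramolecular N-alkylation of the sodium lactamate (6-exo-tet SN2 at a primary carbon) closes ring B, since the N–H is more acidic than the ester α-C–H and Cα has no hydrogen.

Step 26
Reactants: 41 tetracyclic lactam ester
Product: 43 α-diazo ester of 41, via α-trifluoroacetyl ester 42 (not isolated)
Conditions: LiN(SiMe3)2, THF, −78 °C; CF3CO2CH2CF3; aq. HCl wash; then 4-AcNHC6H4SO2N3, Et3N, H2O (1 equiv), MeCN, rt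
Reagents that add atoms: 4-acetamidobenzenesulfonyl azide CC(=O)Nc1ccc(cc1)S(=O)(=O)N=[N+]=[N-]
Why: In this detrifluoroacetylative Regitz diazo transfer the ester CH2 is the only enolisable position, and the temporary trifluoroacetyl group makes it acidic enough for transfer with Et3N.

Step 27
Reactants: 43 α-diazo ester
Product: 44 pentacyclic bis-TBS ether (ring E closed, ester CH as a mixture of epimers)
Conditions: Rh2(O2CCPh3)4 (1 mol %), CH2Cl2, −20 °C → rt, slow addition
Reagents that add atoms: none
Why: In this rhodium-carbenoid 1,5 C–H insertion of an α-diazo ester, Cα holds the arm over one face of ring D, so only the allylic C–H on that face is in reach and insertion with retention sets the allylic CH; the near-eclipsed torsion to that CH2 favours it over the staggered CH2 groups on Cq, and the bulky carboxylate ligands slow the 1,2-hydride shift.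

Step 28
Reactants: 44 pentacyclic ester (epimer mixture)
Product: 45 pentacyclic ester with the ester CH configured as in the target
Conditions: KN(SiMe3)2, THF, −78 → −40 °C; 2,6-di-tert-butyl-4-methylphenol, −78 °C
Reagents that add atoms: none
Why: On deprotonation and kinetic reprotonation of the ester enolate the proton arrives on the open convex face of the bicyclo[3.3.0]octene (the other face is covered by CH2OTBS and ring D), which places the ester on the concave face and converges both epimers.

Step 29
Reactants: 45 pentacyclic bis-TBS ether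
Product: 46 primary alcohol (secondary TBS ether kept)
Conditions: HF·pyridine, pyridine, THF, 0 °C
Reagents that add atoms: none
Why: Buffered fluoride cleaves the primary TBS ether well before the secondary one, which is flanked by CHCH3.

Step 30
Reactants: 46 primary alcohol
Product: 47 acetate of 46
Conditions: Ac2O, pyridine, DMAP (cat.), CH2Cl2, rt
Reagents that add atoms: acetic anhydride CC(=O)OC(C)=O
Why: DMAP-catalysed acetylation of the only free hydroxyl group is too weakly basic to epimerise the ester CH.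

Step 31
Reactants: 47 acetate
Product: 48 CNP0296366.1
Conditions: HF (48 % aq.), MeCN, rt
Reagents that add atoms: none
Why: Acidic fluoride desilylation frees the secondary alcohol without touching the acetate, the methyl ester, the lactam or the tetrasubstituted alkene.

**Compound list**
1 | 1,2-dibromocyclopentene | BrC1=C(Br)CCC1 | starting material
2 | tert-butyl bromoacetate | CC(C)(C)OC(=O)CBr | starting material
3 | (2-tert-butoxy-2-oxoethyl)zinc bromide | CC(C)(C)OC(=O)C[Zn]Br | intermediate
4 | tert-butyl 2-(2-bromocyclopent-1-en-1-yl)acetate | CC(C)(C)OC(=O)CC1=C(Br)CCC1 | intermediate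
5 | methyl acrylate | C=CC(=O)OC | starting material
6 | 1-tert-butyl 5-methyl 2-(2-bromocyclopent-1-en-1-yl)pentanedioate (racemic) | COC(=O)CCC(C(=O)OC(C)(C)C)C1=C(Br)CCC1 | intermediate
7 | 2-(2-bromocyclopent-1-en-1-yl)-5-methoxy-5-oxopentanoic acid (racemic) | COC(=O)CCC(C(=O)O)C1=C(Br)CCC1 | intermediate
8 | methyl 4-(2-bromocyclopent-1-en-1-yl)-5-chloro-5-oxopentanoate (racemic) | COC(=O)CCC(C(Cl)=O)C1=C(Br)CCC1 | intermediate
9 | benzyl (R)-glycidyl ether | C1O[C@H]1COCc1ccccc1 | starting material
10 | (2R)-1-(benzyloxy)but-3-en-2-ol | O[C@@H](COCc1ccccc1)C=C | intermediate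
11 | (2R)-1-(benzyloxy)but-3-en-2-yl methyl carbonate | COC(=O)O[C@@H](COCc1ccccc1)C=C | intermediate
12 | dimethyl malonate | COC(=O)CC(=O)OC | starting material
13 | dimethyl 2-[(2S)-1-(benzyloxy)but-3-en-2-yl]propanedioate | COC(=O)C(C(=O)OC)[C@@H](COCc1ccccc1)C=C | intermediate
14 | methyl (3R)-3-[(benzyloxy)methyl]pent-4-enoate | COC(=O)C[C@@H](COCc1ccccc1)C=C | intermediate
15 | (2S)-2-isopropyl-3,6-dimethoxy-2,5-dihydropyrazine | CC(C)[C@@H]1N=C(OC)CN=C1OC | starting material
16 | methacrolein | CC(=C)C=O | starting material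
17 | lithiated bislactim ether | [Li+].CC(C)[C@@H]1N=C(OC)[CH-]N=C1OC | intermediate
18 | tris(diethylamido)titanium azaenolate of 15 | CC(C)[C@@H]1N=C(OC)C([Ti](N(CC)CC)(N(CC)CC)N(CC)CC)N=C1OC | intermediate
19 | syn aldol adduct (2R,5S,1'S) | CC(C)[C@@H]1N=C(OC)[C@@H]([C@@H](O)C(C)=C)N=C1OC | intermediate
20 | TBS ether of 19 | CC(C)[C@@H]1N=C(OC)[C@@H]([C@@H](O[Si](C)(C)C(C)(C)C)C(C)=C)N=C1OC | intermediate
21 | catechol boronate | CC(C)[C@@H]1N=C(OC)[C@@H]([C@@H](O[Si](C)(C)C(C)(C)C)[C@H](C)CB2Oc3ccccc3O2)N=C1OC | intermediate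
22 | primary alcohol (syn methyl/silyloxy) | CC(C)[C@@H]1N=C(OC)[C@@H]([C@@H](O[Si](C)(C)C(C)(C)C)[C@H](C)CO)N=C1OC | intermediate
23 | primary mesylate | CC(C)[C@@H]1N=C(OC)[C@@H]([C@@H](O[Si](C)(C)C(C)(C)C)[C@H](C)COS(C)(=O)=O)N=C1OC | intermediate
24 | methyl (2R,3S,4R)-2-amino-3-(TBS-oxy)-4-methyl-5-(mesyloxy)pentanoate | COC(=O)[C@H](N)[C@@H](O[Si](C)(C)C(C)(C)C)[C@H](C)COS(C)(=O)=O | intermediate
25 | methyl (2R,3S,4R)-3-(TBS-oxy)-4-methylpyrrolidine-2-carboxylate | COC(=O)[C@H]1[C@@H](O[Si](C)(C)C(C)(C)C)[C@H](C)CN1 | intermediate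
26 | N-PMB derivative of 25 | COC(=O)[C@H]1[C@@H](O[Si](C)(C)C(C)(C)C)[C@H](C)CN1Cc1ccc(OC)cc1 | intermediate
27 | (2R,3S,4R)-3-(TBS-oxy)-1-PMB-4-methylpyrrolidine-2-carbaldehyde | O=C[C@H]1[C@@H](O[Si](C)(C)C(C)(C)C)[C@H](C)CN1Cc1ccc(OC)cc1 | intermediate
28 | lithium aldolate | [Li+].COC(=O)C([C@@H](COCc1ccccc1)C=C)C([O-])[C@H]1[C@@H](O[Si](C)(C)C(C)(C)C)[C@H](C)CN1Cc1ccc(OC)cc1 | intermediate
29 | β-acetoxy ester (mixture at the two new centres) | COC(=O)C([C@@H](COCc1ccccc1)C=C)C(OC(C)=O)[C@H]1[C@@H](O[Si](C)(C)C(C)(C)C)[C@H](C)CN1Cc1ccc(OC)cc1 | intermediate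
30 | E enoate | COC(=O)/C([C@@H](COCc1ccccc1)C=C)=C/[C@H]1[C@@H](O[Si](C)(C)C(C)(C)C)[C@H](C)CN1Cc1ccc(OC)cc1 | intermediate
31 | E allylic alcohol | OC/C([C@@H](COCc1ccccc1)C=C)=C/[C@H]1[C@@H](O[Si](C)(C)C(C)(C)C)[C@H](C)CN1Cc1ccc(OC)cc1 | intermediate
32 | N-PMB 2-alkenyl-3-silyloxy-4-methylpyrrolidine (key-step precursor) | CC(C)(C)[Si](C)(C)OC/C([C@@H](COCc1ccccc1)C=C)=C/[C@H]1[C@@H](O[Si](C)(C)C(C)(C)C)[C@H](C)CN1Cc1ccc(OC)cc1 | intermediate
33 | ketene from 8 | COC(=O)CCC(=C=O)C1=C(Br)CCC1 | intermediate
34 | acylammonium enolate | COC(=O)CC/C(C1=C(Br)CCC1)=C(/[O-])[N@+]2(Cc3ccc(OC)cc3)C[C@@H](C)[C@H](O[Si](C)(C)C(C)(C)C)[C@@H]2/C=C(\[C@H](C=C)COCc4ccccc4)CO[Si](C)(C)C(C)(C)C | intermediate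
35 | nine-membered E-alkenyl lactam with both quaternary carbons (key-step product) | COC(=O)CC[C@]1(C2=C(Br)CCC2)C(=O)N(Cc2ccc(OC)cc2)C[C@@H](C)[C@H](O[Si](C)(C)C(C)(C)C)/C=C/[C@@]1(CO[Si](C)(C)C(C)(C)C)[C@@H](COCc2ccccc2)C=C | intermediate
36 | B-alkyl-9-BBN adduct of 35 | COC(=O)CC[C@]1(C2=C(Br)CCC2)C(=O)N(Cc2ccc(OC)cc2)C[C@@H](C)[C@H](O[Si](C)(C)C(C)(C)C)/C=C/[C@@]1(CO[Si](C)(C)C(C)(C)C)[C@@H](COCc2ccccc2)CCB2C3CCCC2CCC3 | intermediate
37 | tricyclic N-PMB lactam (rings A, C, D) | COC(=O)CC[C@@]12C3=C(CCC3)CC[C@H](COCc4ccccc4)[C@]1(CO[Si](C)(C)C(C)(C)C)/C=C/[C@@H](O[Si](C)(C)C(C)(C)C)[C@H](C)CN(Cc4ccc(OC)cc4)C2=O | intermediate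
38 | saturated N-PMB lactam alcohol | COC(=O)CC[C@@]12C3=C(CCC3)CC[C@H](CO)[C@]1(CO[Si](C)(C)C(C)(C)C)CC[C@@H](O[Si](C)(C)C(C)(C)C)[C@H](C)CN(Cc4ccc(OC)cc4)C2=O | intermediate
39 | N–H lactam alcohol | COC(=O)CC[C@@]12C3=C(CCC3)CC[C@H](CO)[C@]1(CO[Si](C)(C)C(C)(C)C)CC[C@@H](O[Si](C)(C)C(C)(C)C)[C@H](C)CNC2=O | intermediate
40 | N–H lactam mesylate | COC(=O)CC[C@@]12C3=C(CCC3)CC[C@H](COS(C)(=O)=O)[C@]1(CO[Si](C)(C)C(C)(C)C)CC[C@@H](O[Si](C)(C)C(C)(C)C)[C@H](C)CNC2=O | intermediate
41 | tetracyclic lactam ester (rings A–D) | COC(=O)CC[C@@]12C(=O)N3C[C@@H](CCC4=C1CCC4)[C@]2(CO[Si](C)(C)C(C)(C)C)CC[C@@H](O[Si](C)(C)C(C)(C)C)[C@H](C)C3 | intermediate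
42 | α-trifluoroacetyl ester | COC(=O)C(C(=O)C(F)(F)F)C[C@@]12C(=O)N3C[C@@H](CCC4=C1CCC4)[C@]2(CO[Si](C)(C)C(C)(C)C)CC[C@@H](O[Si](C)(C)C(C)(C)C)[C@H](C)C3 | intermediate
43 | α-diazo ester | COC(=O)C(=[N+]=[N-])C[C@@]12C(=O)N3C[C@@H](CCC4=C1CCC4)[C@]2(CO[Si](C)(C)C(C)(C)C)CC[C@@H](O[Si](C)(C)C(C)(C)C)[C@H](C)C3 | intermediate
44 | pentacyclic bis-TBS ether, ester CH as epimer mixture | COC(=O)C1C[C@@]23C(=O)N4C[C@@H](CCC5=C2[C@@H]1CC5)[C@]3(CO[Si](C)(C)C(C)(C)C)CC[C@@H](O[Si](C)(C)C(C)(C)C)[C@H](C)C4 | intermediate
45 | pentacyclic bis-TBS ether, ester CH as in the target | COC(=O)[C@@H]1C[C@@]23C(=O)N4C[C@@H](CCC5=C2[C@@H]1CC5)[C@]3(CO[Si](C)(C)C(C)(C)C)CC[C@@H](O[Si](C)(C)C(C)(C)C)[C@H](C)C4 | intermediate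
46 | primary alcohol | COC(=O)[C@@H]1C[C@@]23C(=O)N4C[C@@H](CCC5=C2[C@@H]1CC5)[C@]3(CO)CC[C@@H](O[Si](C)(C)C(C)(C)C)[C@H](C)C4 | intermediate
47 | acetate, secondary TBS ether | COC(=O)[C@@H]1C[C@@]23C(=O)N4C[C@@H](CCC5=C2[C@@H]1CC5)[C@]3(COC(C)=O)CC[C@@H](O[Si](C)(C)C(C)(C)C)[C@H](C)C4 | intermediate
48 | CNP0296366.1 | COC(=O)[C@@H]1C[C@@]23C(=O)N4C[C@@H](CCC5=C2[C@@H]1CC5)[C@]3(COC(C)=O)CC[C@@H](O)[C@H](C)C4 | target

Total step count: 31. Longest linear sequence: 23 steps (steps 9–31, from 15).

**Steps most likely to fail**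

1. Step 20.
- What may go wrong: formation of the crowded acylammonium enolate may be so unfavourable and reversible that the ketene dimerises. Chloride may strip the PMB group before the shift occurs. Leakage through a boat would erode the Cα configuration.
- Fallback (known chemistry; it replaces the reversible zwitterion by a covalent amide): it sets out from 32 and 8.
  - Heating the two in toluene without base lets chloride remove the PMB group from the acylammonium salt (von Braun-type dealkylation) and gives the N-acylpyrrolidine F1.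
  - LiN(SiMe3)2 in refluxing toluene removes the doubly activated Cα–H, and the amide enolate undergoes the known anionic aza-Claisen ring expansion, with the same enolate geometry and chair, to the N–H E-azoninone F2.
  - 9-BBN gives the B-alkyl borane F3, and palladium-catalysed closure as in step 21 gives the tricyclic N–H lactam F4.
  - Hydrogenation as in step 22 comes back to the route at 39, so step 23 is not needed.

2. Step 27.
- What may go wrong: the lactam carbonyl oxygen may capture the carbenoid as a five-membered carbonyl ylide. A 1,2-hydride shift may give the enoate. Insertion may occur into the CH2 groups on Cq.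
- Fallback (photochemical hydrogen abstraction in place of a metal carbenoid): it sets out from 41.
  - KN(SiMe3)2 and 2-(phenylsulfonyl)-3-phenyloxaziridine give the α-hydroxy ester F5, and Dess–Martin periodinane gives the α-keto ester F6.
  - On irradiation (350 nm, benzene) the excited keto group finds no γ-hydrogen, because Cα and its three other neighbours carry none. It therefore abstracts the weak allylic δ-hydrogen of ring D, and Norrish–Yang closure of the biradical gives the ring E cyclopentanol F7.
  - SmI2–HMPA with pivalic acid removes the α-hydroxy group, and convex-face protonation of the samarium enolate comes back to the route at 45.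

3. Step 21.
- What may go wrong: oxidative addition at the hindered tetrasubstituted vinyl bromide next to Cα may be slow, and so may the seven-membered closure. Protodeboronation or β-hydride elimination could then take over, and warming could start a Cope rearrangement of the 1,5-diene units.
- Fallback (alkene metathesis in place of an sp3–sp2 coupling): it sets out from 35.
  - Stille coupling with the small tributyl(vinyl)stannane (Pd(PPh3)4, CuCl, LiCl, DMSO) gives the 2-vinylcyclopentenyl lactam F8.
  - Ring-closing metathesis with the second-generation Grubbs catalyst joins the two vinyl groups and gives the ring C cycloheptadiene F9. The ring A alkene is shielded by Cq and CH(OTBS).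
  - Hydrogenation over Pd/C saturates both disubstituted alkenes, removes the benzyl group, and comes back to the route at 38.

**Further compounds**
F1 | step 20 | N-acylpyrrolidine | COC(=O)CCC(C1=C(Br)CCC1)C(=O)N1C[C@@H](C)[C@H](O[Si](C)(C)C(C)(C)C)[C@@H]1/C=C(\[C@H](C=C)COCc1ccccc1)CO[Si](C)(C)C(C)(C)C
F2 | step 20 | N–H E-azoninone | COC(=O)CC[C@]1(C2=C(Br)CCC2)C(=O)NC[C@@H](C)[C@H](O[Si](C)(C)C(C)(C)C)/C=C/[C@@]1(CO[Si](C)(C)C(C)(C)C)[C@@H](COCc2ccccc2)C=C
F3 | step 20 | B-alkyl borane | COC(=O)CC[C@]1(C2=C(Br)CCC2)C(=O)NC[C@@H](C)[C@H](O[Si](C)(C)C(C)(C)C)/C=C/[C@@]1(CO[Si](C)(C)C(C)(C)C)[C@@H](COCc2ccccc2)CCB2C3CCCC2CCC3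
F4 | step 20 | tricyclic N–H lactam | COC(=O)CC[C@@]12C3=C(CCC3)CC[C@H](COCc4ccccc4)[C@]1(CO[Si](C)(C)C(C)(C)C)/C=C/[C@@H](O[Si](C)(C)C(C)(C)C)[C@H](C)CNC2=O
F5 | step 27 | α-hydroxy ester | COC(=O)C(O)C[C@@]12C(=O)N3C[C@@H](CCC4=C1CCC4)[C@]2(CO[Si](C)(C)C(C)(C)C)CC[C@@H](O[Si](C)(C)C(C)(C)C)[C@H](C)C3
F6 | step 27 | α-keto ester | COC(=O)C(=O)C[C@@]12C(=O)N3C[C@@H](CCC4=C1CCC4)[C@]2(CO[Si](C)(C)C(C)(C)C)CC[C@@H](O[Si](C)(C)C(C)(C)C)[C@H](C)C3
F7 | step 27 | ring E cyclopentanol | COC(=O)C1(O)C[C@@]23C(=O)N4C[C@@H](CCC5=C2[C@@H]1CC5)[C@]3(CO[Si](C)(C)C(C)(C)C)CC[C@@H](O[Si](C)(C)C(C)(C)C)[C@H](C)C4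
F8 | step 21 | 2-vinylcyclopentenyl lactam | COC(=O)CC[C@]1(C2=C(C=C)CCC2)C(=O)N(Cc2ccc(OC)cc2)C[C@@H](C)[C@H](O[Si](C)(C)C(C)(C)C)/C=C/[C@@]1(CO[Si](C)(C)C(C)(C)C)[C@@H](COCc2ccccc2)C=C
F9 | step 21 | ring C cycloheptadiene | COC(=O)CC[C@@]12C3=C(CCC3)/C=C\[C@H](COCc4ccccc4)[C@]1(CO[Si](C)(C)C(C)(C)C)/C=C/[C@@H](O[Si](C)(C)C(C)(C)C)[C@H](C)CN(Cc4ccc(OC)cc4)C2=O
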